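All constants were chosen freely; what happens was integrated by code.

Tuesday's flask repeats Monday's run at a higher temperature, and two chemists argue over what the heat did to the ring.

- Monday's: substrate 1.5 M; activator 2.70 M; temperature 80 °C; time 80 s
- Tuesday's: substrate 1.5 M; activator 2.70 M; temperature 100 °C; time 80 s

    activated form → ring (k1 = 0.057 s⁻¹, Ea1 = 88.0 kJ mol⁻¹)
    activated form → side product (k2 = 0.10 s⁻¹, Ea2 = 95.0 kJ mol⁻¹)
    substrate + activator → activated form (k3 = 0.023 L mol⁻¹ s⁻¹, Ea3 = 65.0 kJ mol⁻¹)
    substrate + activated form → open dimer (k4 = 0.097 L mol⁻¹ s⁻¹, Ea4 = 52.0 kJ mol⁻¹)
    activator → decomposition product (k5 = 9.0 × 10⁻⁵ s⁻¹, Ea5 = 104 kJ mol⁻¹)
    2 activator → homo dimer (k6 = 0.0061 L mol⁻¹ s⁻¹, Ea6 = 79.0 kJ mol⁻¹)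
    (constants at 80 °C)

- percentages count the substrate that a species holds: one open dimer counts as two
- where a step has two of a species, its rate is k times that concentration squared, and two are used at each turn
- all constants are for 80 °C and move with temperature by the activation energies

- the flask with the highest share of ring in all that became ring or open dimer or side product ("all alike" if they lie within 1.5 percentage points) (Monday's / Tuesday's / all alike)
- share of ring in all that became ring or open dimer or side product, Monday's
- share of ring in all that became ring or open dimer or side product, Tuesday's

Activated form can close to ring, fall to side product, or be caught by substrate to give open dimer, which holds two substrates. Counting substrate lost, the catching step therefore weighs double. I keep one number for each flask: two times the catching constant times the substrate charge, over the closing and falling constants summed. It is 1.85 for Monday's and, with closing faster by a factor of 5.0, falling by 5.66 and catching by 2.6, 0.884 for Tuesday's. This is the crowding number, call it w. Let e be closing over closing plus falling, and a the fraction of the substrate charge still present. The ring's share of the product forming at any moment, counted in substrate, is then e divided by one plus w times a.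

The first chemist looks at thin substrate, where a is near zero and the share is e. That gives 36.3% on Monday's and 33.4% on Tuesday's, lower because falling has the higher activation energy, so this chemist backs Monday's. The second looks at the full charge, where a is one, and gets 12.7% on Monday's and 17.7% on Tuesday's, so backs Tuesday's.

I join the two ends. On Monday's flask activated form lasts 3.31 s at the start, shorter than the 16.1 s substrate takes to be activated, so I treat it as a passing stock, a steady state. Averaging the share as a falls from one to zero, although the flasks are stopped at a set time, gives as my estimate e times the logarithm of one plus w, divided by w. That is 20.5% for Monday's and 23.9% for Tuesday's, so heat costs some e but gains more through the lower w.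

The forecast takes the second side: Tuesday's, with 20% and 23.6%, slightly below mine, on the ground that “heating favours the first-order ring and side-product steps”.

The simulation gives Tuesday's, with 20.2% for Monday's and 23.9% for Tuesday's, while 11% of Monday's substrate and 7.0% of Tuesday's remain at 80.0 s. The first chemist's figure for Tuesday's lies 9.5 percentage points above Tuesday's result, at a crowding number of 0.884, but that view belongs to thin substrate. The neighbour is Tuesday's flask with 0.38 M of substrate. Its crowding number falls to 0.224, and the same average gives 30.1%. That neighbour ends with a ring share of 30.4%, 3 points below the first chemist's figure for Tuesday's, with 8.67% of its substrate in open dimer.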